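The target is a meso succinate that carries two identical 1,4-benzoquinone rings (A and B). In each ring C6=O lies between C1, bonded to the succinate carbon, and C5, bonded to geranyl, whereas C3=O lies between C2–H and C4–H. Both C3–O bonds are disconnected, which leads to a meso bis(2,6-disubstituted phenol) whose only unsubstituted position conjugated with the phenolic oxygen is the para C–H. A twofold Teuber oxidation installs both para oxygens and both quinones in the last step at neutral pH. The bis-phenol comes from iodine-mediated homocoupling of a silyl-protected methyl arylacetate, then methoxide desilylation with equilibration to meso.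

Key step: step 6

Remark: the two stereocentres of the target are (2S,3R) with identical ligand sets, so the compound is the achiral meso form and only the relative configuration has to be controlled; geranyl stands for (2E)-3,7-dimethylocta-2,6-dien-1-yl throughout.

Step 1
Reactants: 1 2-bromophenol; 2 geranyl bromide
Product: 4 2-bromo-6-geranylphenol, via sodium 2-bromophenoxide 3 (not isolated)
Conditions: NaH (1.05 equiv), toluene, 0 °C to rt; then 2, rt, dark; aq. NH4Cl; SiO2
Reagents that add atoms: none
Why: Ambident-phenoxide C-allylation: in toluene the sodium phenoxide reacts as a tight, unsolvated ion pair whose oxygen is shielded by the cation, so its only free ortho carbon attacks the primary allylic bromide in an SN2 sense with retention of the E alkene and the ring then rearomatises, the O-geranyl ether formed alongside being removed on silica.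

Step 2
Reactants: 4 2-bromo-6-geranylphenol
Product: 5 (2-bromo-6-geranylphenoxy)(tert-butyl)dimethylsilane
Conditions: TBSCl, imidazole, DMF, rt to 40 °C
Reagents that add atoms: tert-butyldimethylsilyl chloride (TBSCl), CC(C)(C)[Si](C)(C)Cl
Why: Imidazole-promoted silylation of a phenol, which masks the acidic and oxidisable OH for the zinc, amide-base and iodine steps and can later be removed by methoxide without any acid next to the geranyl chain.

Step 3
Reactants: 5 (2-bromo-6-geranylphenoxy)(tert-butyl)dimethylsilane; 6 methyl bromoacetate
Product: 8 methyl [2-(tert-butyldimethylsilyloxy)-3-geranylphenyl]acetate, via bromozinc ester 7 (not isolated)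
Conditions: 6, Zn dust (TMSCl-activated), THF, rt to 40 °C; then 5, Pd2(dba)3 (2.5 mol %), XPhos (10 mol %), THF, 60 °C
Reagents that add atoms: none
Why: Negishi-type cross-coupling of a Reformatsky reagent (palladium-catalysed α-arylation of an ester under neutral conditions), in which the bulky biaryl phosphine allows oxidative addition at the ortho-substituted C–Br bond, the silyl ether and methyl ester are untouched, and the geranyl alkenes sit meta to the arylpalladium carbon and thus out of reach for Heck cyclisation.

Step 4
Reactants: 8 methyl [2-(tert-butyldimethylsilyloxy)-3-geranylphenyl]acetate (two molecules)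
Product: 11 dimethyl 2,3-bis[2-(tert-butyldimethylsilyloxy)-3-geranylphenyl]succinate (meso/dl mixture), via lithium enolate 9 (not isolated), via α-iodo ester 10 (not isolated)
Conditions: LDA (1.05 equiv), THF, −78 °C; I2 (0.5 equiv) in THF, −78 °C to 0 °C; aq. Na2S2O3
Reagents that add atoms: none
Why: Oxidative enolate homocoupling: half an equivalent of iodine turns half of enolate 9 into the benzylic iodide 10, which the remaining enolate displaces to form the C2–C3 bond, the two new stereocentres being set without control because step 5 equilibrates them, while the low temperature holds back O-to-C silyl migration and the absence of excess base and iodine holds back further dehydrogenation and attack on the alkenes.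

Step 5
Reactants: 11 dimethyl 2,3-bis[2-(tert-butyldimethylsilyloxy)-3-geranylphenyl]succinate (meso/dl mixture)
Product: 13 meso-dimethyl 2,3-bis(3-geranyl-2-hydroxyphenyl)succinate, via disodium bis-phenoxide 12 (not isolated)
Conditions: NaOMe (6 equiv), degassed MeOH/THF, Ar, rt to 40 °C; AcOH, 0 °C; SiO2, dl isomer returned to the same conditions; 13 kept cold and used at once
Reagents that add atoms: none
Why: Methoxide cleaves the aryl silyl ethers by attack at silicon and the same medium epimerises both α-aryl ester centres (by direct enolisation and by reversible lactonisation onto the neighbouring ester, which raises the C–H acidity and is undone by methanol), so this base-mediated thermodynamic equilibration sets the relative configuration in favour of the meso isomer, the one in which the aryl/aryl and ester/ester pairs can all stand anti.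

Step 6
Reactants: 13 meso-dimethyl 2,3-bis(3-geranyl-2-hydroxyphenyl)succinate
Product: 15 meso-dimethyl 2,3-bis(5-geranyl-3,6-dioxocyclohexa-1,4-dien-1-yl)succinate (target), via phenol-quinone 14 (not isolated)
Conditions: ON(SO3K)2 (5 equiv), Aliquat 336 (methyltrioctylammonium chloride, 20 mol %), CH2Cl2 / aq. KH2PO4–K2HPO4 (pH 7), 0 °C to rt, dark, vigorous stirring; rapid SiO2 filtration
Reagents that add atoms: potassium nitrosodisulfonate, [O]N(S(=O)(=O)[O-])S(=O)(=O)[O-].[K+].[K+]
Why: Teuber oxidation run on both rings: one ON(SO3K)2 radical removes the phenolic hydrogen, a second one bonds through its oxygen to the para carbon of the resulting phenoxyl radical, and expulsion of HN(SO3K)2 from that adduct together with the para hydrogen leaves the new C3=O group, so that four equivalents are consumed and the half-oxidised 14 is passed on the way. The closest known reaction type is the nitrosodisulfonate (or Co(salen)/O2) oxidation of 2,6-dialkylphenols, including ones with prenyl-type chains, to 2,6-disubstituted 1,4-benzoquinones. No ring is closed and no stereocentre is created, the meso relationship of C2 and C3 being carried over unchanged from 13. The selectivity needed is para C–O bond formation in preference to ortho attack, to hydrogen abstraction at the ArCH2 and ArCH(CO2Me) positions and to reaction at the trisubstituted alkenes, and it is secured because both ortho carbons of each phenol already bear carbon substituents, which leaves the para C–H as the only open site of high spin density, and because the reagent does not add to unactivated alkenes. The pH 7 buffer protects the quinone-activated α-centres from enolisation and the o-hydroxyaryl esters from lactonisation, and the quaternary ammonium salt carries the dianionic radical into the organic phase where the lipophilic substrate resides.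

Compound list
1 | 2-bromophenol | Oc1ccccc1Br | starting material
2 | geranyl bromide, (2E)-1-bromo-3,7-dimethylocta-2,6-diene | BrC/C=C(\C)CCC=C(C)C | starting material
3 | sodium 2-bromophenoxide | [Na+].[O-]c1ccccc1Br | intermediate
4 | 2-bromo-6-geranylphenol | Oc1c(Br)cccc1C/C=C(\C)CCC=C(C)C | intermediate
5 | (2-bromo-6-geranylphenoxy)(tert-butyl)dimethylsilane | CC(C)(C)[Si](C)(C)Oc1c(Br)cccc1C/C=C(\C)CCC=C(C)C | intermediate
6 | methyl bromoacetate | COC(=O)CBr | starting material
7 | bromo(2-methoxy-2-oxoethyl)zinc (Reformatsky reagent) | COC(=O)C[Zn]Br | intermediate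
8 | methyl [2-(tert-butyldimethylsilyloxy)-3-geranylphenyl]acetate | COC(=O)Cc1cccc(C/C=C(\C)CCC=C(C)C)c1O[Si](C)(C)C(C)(C)C | intermediate
9 | lithium enolate of 8 (enolate geometry not defined) | [Li+].[O-]C(OC)=Cc1cccc(C/C=C(\C)CCC=C(C)C)c1O[Si](C)(C)C(C)(C)C | intermediate
10 | methyl 2-iodo-2-[2-(tert-butyldimethylsilyloxy)-3-geranylphenyl]acetate (racemic) | COC(=O)C(I)c1cccc(C/C=C(\C)CCC=C(C)C)c1O[Si](C)(C)C(C)(C)C | intermediate
11 | dimethyl 2,3-bis[2-(tert-butyldimethylsilyloxy)-3-geranylphenyl]succinate (meso/dl mixture, C2 and C3 undefined) | COC(=O)C(c1cccc(C/C=C(\C)CCC=C(C)C)c1O[Si](C)(C)C(C)(C)C)C(C(=O)OC)c1cccc(C/C=C(\C)CCC=C(C)C)c1O[Si](C)(C)C(C)(C)C | intermediate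
12 | disodium salt of dimethyl 2,3-bis(3-geranyl-2-oxidophenyl)succinate (equilibrating at C2 and C3) | COC(=O)C(c1cccc(C/C=C(\C)CCC=C(C)C)c1[O-])C(C(=O)OC)c1cccc(C/C=C(\C)CCC=C(C)C)c1[O-].[Na+].[Na+] | intermediate
13 | meso-dimethyl 2,3-bis(3-geranyl-2-hydroxyphenyl)succinate, (2R,3S) | COC(=O)[C@H](c1cccc(C/C=C(\C)CCC=C(C)C)c1O)[C@@H](C(=O)OC)c1cccc(C/C=C(\C)CCC=C(C)C)c1O | intermediate
14 | dimethyl 2-(5-geranyl-3,6-dioxocyclohexa-1,4-dien-1-yl)-3-(3-geranyl-2-hydroxyphenyl)succinate (racemic, relative configuration as in 13, one enantiomer drawn) | COC(=O)[C@H](C1=CC(=O)C=C(C/C=C(\C)CCC=C(C)C)C1=O)[C@@H](C(=O)OC)c1cccc(C/C=C(\C)CCC=C(C)C)c1O | intermediate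
15 | meso-dimethyl 2,3-bis(5-geranyl-3,6-dioxocyclohexa-1,4-dien-1-yl)succinate, (2R,3S) | COC(=O)[C@H](C1=CC(=O)C=C(C/C=C(\C)CCC=C(C)C)C1=O)[C@@H](C(=O)OC)C1=CC(=O)C=C(C/C=C(\C)CCC=C(C)C)C1=O | target

Total step count: 6
Longest linear sequence: 6 steps (1 to 15)

Steps most likely to fail

Step 6 (key step). Four things may go wrong:
- The second ring may be oxidised more slowly than the first.
- Hydrogen abstraction at the benzylic–allylic CH2 may compete with para coupling.
- The remaining phenol may add to the quinone ring already formed.
- A long reaction time may allow epimerisation.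

Fallback, from 13 back to 15: the para oxygen is brought in by C–H borylation instead of radical oxidation. [Ir(OMe)(cod)]2, dtbpy and B2pin2 in THF at 60 °C should borylate the only ring C–H without an ortho substituent, which is the one para to oxygen. The OH groups are masked in the flask as O–Bpin and freed again by methanol. This should give the meso bis(pinacol boronate) F1. H2O2 in THF/pH 7 phosphate buffer at 0 °C should turn both C–B bonds into C–OH and give the meso bis-hydroquinone F2. Ag2O and MgSO4 in Et2O then dehydrogenate F2 to 15.

Step 5. Four things may go wrong: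
- The thermodynamic bias towards meso at the bis-phenoxide stage may be small.
- Cleavage of the hindered silyl ethers may lag behind.
- The electron-rich anions may be oxidised by adventitious air.
- Acidification may trigger lactonisation.

Fallback, from 11 back to 13: stereochemical sorting is moved to the protected stage and alkoxide is replaced by buffered fluoride. Compound 11 is equilibrated with DBU in hot toluene, where the silyl ethers persist. The meso bis-silyl ether F3 is separated by crystallisation or chromatography, and the dl fraction is re-equilibrated. F3 is then desilylated with Bu4NF/AcOH in THF at 0 °C, a medium too weakly basic to epimerise or lactonise, to give 13.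

Step 4. Displacement between two hindered secondary benzylic partners may be slow. That gives time for silyl migration to the enolate, proton exchange between enolate and iodide, and further dehydrogenation of the coupled product.

Fallback, from 8 back to 11: the C2–C3 bond is made by radical recombination instead of SN2 displacement. Enolate formation with LiHMDS at −78 °C and quenching with BrCCl2CCl2Br should give the racemic α-bromo ester F4, which is isolated. Stoichiometric CoCl(PPh3)3 (monovalent cobalt) in acetone at rt abstracts bromine, and the benzylic α-ester radicals should dimerise to 11. These radicals lie too far from the geranyl alkenes to cyclise.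

Further compounds
F1 | step 6 | meso-dimethyl 2,3-bis[3-geranyl-2-hydroxy-5-(4,4,5,5-tetramethyl-1,3,2-dioxaborolan-2-yl)phenyl]succinate | COC(=O)[C@H](c1cc(B2OC(C)(C)C(C)(C)O2)cc(C/C=C(\C)CCC=C(C)C)c1O)[C@@H](C(=O)OC)c1cc(B2OC(C)(C)C(C)(C)O2)cc(C/C=C(\C)CCC=C(C)C)c1O
F2 | step 6 | meso-dimethyl 2,3-bis(3-geranyl-2,5-dihydroxyphenyl)succinate | COC(=O)[C@H](c1cc(O)cc(C/C=C(\C)CCC=C(C)C)c1O)[C@@H](C(=O)OC)c1cc(O)cc(C/C=C(\C)CCC=C(C)C)c1O
F3 | step 5 | meso-dimethyl 2,3-bis[2-(tert-butyldimethylsilyloxy)-3-geranylphenyl]succinate | COC(=O)[C@H](c1cccc(C/C=C(\C)CCC=C(C)C)c1O[Si](C)(C)C(C)(C)C)[C@@H](C(=O)OC)c1cccc(C/C=C(\C)CCC=C(C)C)c1O[Si](C)(C)C(C)(C)C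
F4 | step 4 | methyl 2-bromo-2-[2-(tert-butyldimethylsilyloxy)-3-geranylphenyl]acetate (racemic) | COC(=O)C(Br)c1cccc(C/C=C(\C)CCC=C(C)C)c1O[Si](C)(C)C(C)(C)C
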